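Ring A of the target, the thiophene carrying the acyloxymethyl arm, is substituted only at C2 and C5, while C3 and C4 are bare CH. Both of its carbon–sulfur bonds (S1–C2 and S1–C5) are therefore disconnected at once, leaving a conjugated buta-1,3-diyne that a sulfide dianion can bridge. The key step closes ring A in one operation from 5-(5-bromothiophen-2-yl)penta-2,4-diyn-1-ol, a bromothienyl diynol assembled by Cadiot–Chodkiewicz coupling; its free hydroxyl and C–Br bond are spectators. The bromide then serves a Sonogashira coupling with the pre-formed butynyl isovalerate, and the senecioate is installed last.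

Key step: step 4

Remark: the target has no stereocentre. Both esters are introduced after the basic sulfide step, which they would not survive. The Sonogashira coupling is placed before the final acylation so that the thenylic ester never meets zerovalent palladium.

Step 1
Reactants: 1 5-bromothiophene-2-carbaldehyde
Product: 2 2-bromo-5-ethynylthiophene
Conditions: Ohira–Bestmann reagent, K2CO3, MeOH, 0 °C to rt
Reagents that add atoms: Ohira–Bestmann reagent, dimethyl (1-diazo-2-oxopropyl)phosphonate, COP(=O)(OC)C(=[N+]=[N-])C(C)=O
Why: Ohira–Bestmann (Seyferth–Gilbert) homologation, in which methanolysis of the reagent releases the diazomethylphosphonate anion that olefinates the non-enolisable heteroaryl aldehyde to a diazoalkene, which loses N2 and rearranges to the terminal alkyne under carbonate conditions that leave the C–Br bond alone.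

Step 2
Reactants: 3 prop-2-yn-1-ol
Product: 4 3-bromoprop-2-yn-1-ol
Conditions: NBS, AgNO3 (cat.), acetone, rt, dark
Reagents that add atoms: N-bromosuccinimide, O=C1CCC(=O)N1Br
Why: AgNO3-catalysed electrophilic bromination of a terminal alkyne through its alkynylsilver intermediate is a standard entry to 1-bromoalkynes and does not touch the primary alcohol; the product should be used without distillation.

Step 3
Reactants: 2 2-bromo-5-ethynylthiophene; 4 3-bromoprop-2-yn-1-ol
Product: 5 5-(5-bromothiophen-2-yl)penta-2,4-diyn-1-ol
Conditions: CuCl (cat.), NH2OH·HCl, n-BuNH2, H2O/Et2O, 0 °C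
Reagents that add atoms: none
Why: Cadiot–Chodkiewicz coupling, in which the alkynylcopper species formed from 2 couples with bromoalkyne 4 to give the unsymmetrical diyne, hydroxylamine keeping copper monovalent so that oxidative homocoupling is held back and the thienyl C–Br bond stays inert at 0 °C.

Step 4
Reactants: 5 5-(5-bromothiophen-2-yl)penta-2,4-diyn-1-ol
Product: 7 (5'-bromo-2,2'-bithiophen-5-yl)methanol, via Z-enynethiolate 6 (not isolated)
Conditions: Na2S·9H2O, KOH (cat.), DMSO, rt; then aq. NH4Cl
Reagents that add atoms: sodium sulfide, used as the nonahydrate Na2S·9H2O, [Na+].[Na+].[S-2]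
Why: Hydrosulfide, present once Na2S dissolves in wet DMSO, adds anti to a terminal carbon of the diyne (drawn at C2 of the pentadiynol; attack at C5 converges on the same ring) and protonation by water gives the Z-enynethiolate 6, in which sulfur sits cis to the remaining alkyne. The thiolate then closes ring A by 5-endo-dig attack on the far alkyne carbon, and protonation of the vinyl anion delivers the aromatic thiophene, so that the S1–C2 and S1–C5 bonds are both made in one flask. The closest known reaction type is the conversion of 1,4-disubstituted buta-1,3-diynes into 2,5-disubstituted thiophenes with Na2S or NaSH in basic polar media. No stereocentre is formed, and the Z geometry of 6 follows from anti addition and vanishes on aromatisation. The step needs chemoselectivity only, since both regiochemical modes of addition lead to 7: the diyne, polarised by conjugation with ring B, is a much better acceptor for the soft sulfur nucleophile than the C–Br bond of the unactivated bromothiophene, and neither hydroxide nor the propargylic alkoxide can compete with hydrosulfide at room temperature. Excess sulfide and moderate dilution should keep thiolate 6 from adding to a second diyne molecule.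

Step 5
Reactants: 8 but-3-yn-1-ol; 9 3-methylbutanoyl chloride
Product: 10 but-3-yn-1-yl 3-methylbutanoate
Conditions: Et3N, DMAP (cat.), CH2Cl2, 0 °C to rt
Reagents that add atoms: none
Why: DMAP-catalysed nucleophilic acyl substitution of an acid chloride by a primary alcohol, with the terminal alkyne as a bystander.

Step 6
Reactants: 7 (5'-bromo-2,2'-bithiophen-5-yl)methanol; 10 but-3-yn-1-yl 3-methylbutanoate
Product: 11 4-[5'-(hydroxymethyl)-2,2'-bithiophen-5-yl]but-3-yn-1-yl 3-methylbutanoate
Conditions: Pd(PPh3)2Cl2 (cat.), CuI (cat.), Et3N, THF, 60 °C, degassed
Reagents that add atoms: none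
Why: Sonogashira coupling, in which the 2-bromothiophene C–Br bond adds oxidatively to zerovalent palladium generated from Pd(PPh3)2Cl2, the alkynylcopper species of 10 transmetalates and reductive elimination forms the C(sp2)–C(sp) bond, while the free primary alcohol and the saturated ester tolerate the amine base.

Step 7
Reactants: 11 4-[5'-(hydroxymethyl)-2,2'-bithiophen-5-yl]but-3-yn-1-yl 3-methylbutanoate; 12 3-methylbut-2-enoyl chloride
Product: 13 {5'-[4-(3-methylbutanoyloxy)but-1-yn-1-yl]-2,2'-bithiophen-5-yl}methyl 3-methylbut-2-enoate
Conditions: pyridine, CH2Cl2, 0 °C
Reagents that add atoms: none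
Why: Acylation of the primary thenylic alcohol by nucleophilic acyl substitution with pyridine as the only base, which is too weak to turn the acid chloride into the vinylketene that would lead to the deconjugated 3-methylbut-3-enoate, so the conjugated ester is expected.

Compound list
1 | 5-bromothiophene-2-carbaldehyde | O=Cc1ccc(Br)s1 | starting material
2 | 2-bromo-5-ethynylthiophene | C#Cc1ccc(Br)s1 | intermediate
3 | prop-2-yn-1-ol | C#CCO | starting material
4 | 3-bromoprop-2-yn-1-ol | OCC#CBr | intermediate
5 | 5-(5-bromothiophen-2-yl)penta-2,4-diyn-1-ol | OCC#CC#Cc1ccc(Br)s1 | intermediate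
6 | sodium (Z)-5-(5-bromothiophen-2-yl)-1-hydroxypent-2-en-4-yne-2-thiolate | OC/C([S-])=C/C#Cc1ccc(Br)s1.[Na+] | intermediate
7 | (5'-bromo-2,2'-bithiophen-5-yl)methanol | OCc1ccc(-c2ccc(Br)s2)s1 | intermediate
8 | but-3-yn-1-ol | C#CCCO | starting material
9 | 3-methylbutanoyl chloride | CC(C)CC(=O)Cl | starting material
10 | but-3-yn-1-yl 3-methylbutanoate | C#CCCOC(=O)CC(C)C | intermediate
11 | 4-[5'-(hydroxymethyl)-2,2'-bithiophen-5-yl]but-3-yn-1-yl 3-methylbutanoate | OCc1ccc(-c2ccc(C#CCCOC(=O)CC(C)C)s2)s1 | intermediate
12 | 3-methylbut-2-enoyl chloride | CC(C)=CC(=O)Cl | starting material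
13 | {5'-[4-(3-methylbutanoyloxy)but-1-yn-1-yl]-2,2'-bithiophen-5-yl}methyl 3-methylbut-2-enoate | CC(C)=CC(=O)OCc1ccc(-c2ccc(C#CCCOC(=O)CC(C)C)s2)s1 | target

Total step count: 7.
Longest linear sequence: 5 steps (1 → 2 → 5 → 7 → 11 → 13, that is steps 1, 3, 4, 6 and 7).

Steps most likely to fail

Step 4. The ring closure may stall at the open-chain stage, the enethiolate may add to a second diyne and give oligomeric vinyl sulfides, or the base may degrade the diynol. In that case ring A would be taken from a cross-coupling and not built. Setting out from 1, Suzuki–Miyaura coupling with thiophen-2-ylboronic acid (Pd(PPh3)4, K2CO3, DME/H2O, 80 °C) should give 2,2'-bithiophene-5-carbaldehyde F1. NBS in DMF at room temperature should then brominate the only free α-position, C5' of the aldehyde-free ring, to give 5'-bromo-2,2'-bithiophene-5-carbaldehyde F2. Reduction with NaBH4 in MeOH at 0 °C should return to the route at 7.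

Step 3. The coupling may be eroded by homocoupling of either partner, or the volatile, polymerisation-prone alkyne 2 and the labile bromoalkyne 4 may be lost before they meet. The roles of the partners would then be exchanged. Setting out from 1, Corey–Fuchs olefination (CBr4, PPh3, CH2Cl2, 0 °C) should give 2-bromo-5-(2,2-dibromoethenyl)thiophene F3. DBU in MeCN at room temperature should eliminate HBr to give 2-bromo-5-(bromoethynyl)thiophene F4. CuCl-catalysed coupling of F4 with an excess of inexpensive 3 (NH2OH·HCl, n-BuNH2, 0 °C) should return to the route at 5, so that neither 2 nor 4 is needed.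

Step 7. The acid chloride may be deconjugated through its vinylketene during acylation, which would deliver the β,γ-unsaturated ester. The alcohol and not the acid would then be activated. Setting out from 11, Mitsunobu esterification with 3-methylbut-2-enoic acid (PPh3, DIAD, THF, 0 °C) should arrive directly at 13 without any ketene-forming acyl species. This fallback makes no compound outside the list (none F0).

Further compounds
F1 | step 4 | 2,2'-bithiophene-5-carbaldehyde | O=Cc1ccc(-c2cccs2)s1
F2 | step 4 | 5'-bromo-2,2'-bithiophene-5-carbaldehyde | O=Cc1ccc(-c2ccc(Br)s2)s1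
F3 | step 3 | 2-bromo-5-(2,2-dibromoethenyl)thiophene | BrC(Br)=Cc1ccc(Br)s1
F4 | step 3 | 2-bromo-5-(bromoethynyl)thiophene | BrC#Cc1ccc(Br)s1
F0 | step 7 | none | none
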